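## The problem

Compound 13 is a monocyclic monoterpene ether. The cyclohexene ring is numbered C1 (methyl-bearing alkene carbon), C2 (=CH), C3 (CH2), C4 (CH–O), C5 (CMe2) and C6 (CH). It carries an isovalerate at C4 and, through the exocyclic methylene C7 on C6, the 7-oxygen of umbelliferone. No rings are fused. The difficulty lies in the contiguous C4–C5–C6 triad, where a quaternary carbon is flanked by the only two stereocentres, (4R) and (6S).

C4–O and C6–C7 are 1,3-related and lie on the same ring face, so a two-atom O–C7 bridge can join them. C4 can therefore dictate C6 through a tether, whereas C6 offers no comparable hold on C4. The absolute configuration thus reduces to one carbinol centre.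

- **Fragile groups:** The coumarin lactone tolerates no hydride, organometallic or hydroxide reagent. The isovalerate is open to hydrolysis and acyl transfer. The C1=C2 alkene, with its allylic tertiary C6–H, can migrate or be lost to diene formation under strong acid or base. Both acyl-type groups therefore belong at the end.
- **Hindered substitution:** The C7–O bond has to be made at a β-branched primary carbon next to the quaternary centre.
- **Enabling feature:** C4 is a secondary carbinol bonded to C5, which carries two methyl groups and C6. If C6 is written as an alkene carbon, the array O–C4H–C5Me2–C6H=C is a reverse-prenyl (1,1-dimethylallyl) carbinol, the retron of a carbonyl tert-prenylation.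

## Retrosynthesis

**13 ⇒ 11 + 12.** The first cut is the C7–O bond to the coumarin.
- Cutting the ester first would leave a hydroxy ether that can only come from a differentiated diol. Cutting the aryl–O bond would demand a metal-catalysed coupling next to a C4 oxygen function.
- The alkyl–O cut removes nine carbons and the most fragile ring system in one move. Phenol 12 enters last, so its lactone meets nothing harsher than a carbonate.
- The forward substitution at a β-branched primary carbon must outrun elimination of the allylic C6–H. This is the reason for iodide as leaving group in 11 and a weakly basic phenoxide.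

**11 ⇒ 8 + 9 (through 10).** The acyl–O bond at C4 and the C7–I bond are cut together, and C7 is reconnected to the C4 oxygen.
- A stepwise alternative through a diol would require telling two hydroxyl groups apart and activating one of them.
- Here one ether oxygen and one reagent, acyl iodide 10 made from 9, supply both the ester and the leaving group. Oxabicycle 8 has ten carbons, no protecting group, and both stereocentres locked cis.
- Iodide must attack the acyloxonium ion at primary C7 and leave the C4–O bond alone, so that C4 keeps its configuration.

**8 ⇒ 6 (through 7).** The C6–C7 bond is cut.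
- Cutting O–C7 instead would lead to a hydroxymethyl cyclohexenol whose C6 centre would still have to be set independently.
- The C–C cut lets an oxocarbenium ion 7, hung on the C4 oxygen, reach C6 of a C6=C1 alkene. The bridge can span only one face, so the second stereocentre comes from the first. The alkene moves to C1=C2 in the same event.
- The precursor has a single stereocentre. Bond formation must occur at C6 (tertiary cation at C1) and the proton must be lost from C2.

**6 ⇒ 5.** The acetal O–CH2 bond is cut.
- The formaldehyde carbon C7 is brought in as a 2-methoxyethoxymethyl (MEM) ether rather than a methoxymethyl ether. The two distal oxygens chelate the Lewis acid, so ionisation takes place on the side remote from the ring.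
- The forward step is a routine protection of a hindered secondary alcohol.

**5 ⇒ 4.** The C1=C6 double bond is cut by a metathesis transform.
- No other ring bond opens to a chain that is as informative. This one unveils a vinyl group on the quaternary carbon and an isopropenyl terminus, that is, a reverse-prenyl carbinol with a simple side chain.
- The forward closure must join two sluggish alkenes. It is helped by the six-membered ring size and the gem-dimethyl group.

**4 ⇒ 1 + 2 (through 3).** The C4–C5 bond is cut.
- This is the most hindered bond of the molecule. Its formation creates the quaternary carbon and the only independent stereocentre at once.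
- Cutting C3–C4 would need an α-quaternary aldehyde.
- Both fragments are achiral catalogue chemicals. Alcohol 1 serves as the aldehyde (3) precursor and as the hydrogen source for converting allene 2 into the allyl nucleophile.
- The forward reaction must deliver the branched regioisomer and one aldehyde face, and it must leave the 1,1-disubstituted alkene untouched.

## Roads not taken

**Alternative 1:**
- **Cut and key step:** The cut is the C4–O bond of the bridged lactone (1S,5R)-2,8,8-trimethyl-6-oxabicyclo[3.2.1]oct-2-en-7-one A2, traced back to the pinane-type cyclobutanone (1S,5R)-chrysanthenone A1. In the forward step a Baeyer–Villiger monooxygenase and O2 insert oxygen between the carbonyl carbon and the non-allylic bridgehead, with retention.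
- **Merits:** A2 already holds all ten terpene carbons, both stereocentres and the alkene in its final place. Reduction to the diol (1R,5S)-5-(hydroxymethyl)-4,6,6-trimethylcyclohex-3-en-1-ol A3, etherification of its primary hydroxyl with 12 and acylation with 9 would finish the work in four steps from A1. This is shorter than the chosen plan, and it avoids the question of alkene regiochemistry that step 4 has to answer.
- **Weak points:** Both migrating candidates are secondary bridgeheads, and the allylic one is electronically the better migrating group, so the required insertion runs against the intrinsic preference. Peracids would also epoxidise the trisubstituted alkene. The step therefore rests on an enzyme whose regiochemical preference for this bicycle cannot be derived from structure. A1 is a strained, light- and acid-sensitive β,γ-unsaturated cyclobutanone. It must first be secured in the correct enantiomeric series, and that costs extra steps.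
- **Comparison:** The chosen plan offers achiral commercial feedstocks, a ligand-controlled absolute configuration available in either sense, and a key step whose selectivity follows from a closed transition state.

**Alternative 2:**
- **Cut and key step:** The C6–H and C3–H bonds are cut, and the ring is traced to the arene 3-methoxy-2,6-dimethylbenzoic acid A4. Lithium in liquid ammonia reduces it at the carboxyl-bearing and the para carbon to racemic 3-methoxy-2,6-dimethylcyclohexa-2,5-diene-1-carboxylic acid A5.
- **Merits:** The starting material is a cheap arene and the first step is scalable. C7 is present from the start. The C1=C2 alkene is in the correct position, and C4 is masked as an enol ether.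
- **Weak points:** A5 is racemic and nothing in the sequence introduces absolute configuration, so a resolution is needed to reach a single enantiomer. The second methyl group at C5 is still missing. Once the C4 ketone is unmasked, C3 is both α to the carbonyl and allylic, so enolisation there competes with enolisation at C5 and draws the alkene into conjugation. A detour through cyclopropanation of the enol ether and ring opening would add steps. The ketone reduction must then be steered cis to the C6 substituent, the acid must be reduced, and two hydroxyl groups must be told apart.
- **Comparison:** The route is clearly longer than six steps and gives no enantiocontrol. Its only advantages are cost and scale at the outset.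

**Alternative 3:**
- **Cut and key step:** The ester C–O bond at C4 and a C2–H bond are cut. Catalytic SmI2 lets the hydroxy enone (5R)-5-hydroxy-2,4,4-trimethylcyclohex-2-en-1-one A6 and isovaleraldehyde A7 form a C4 hemiacetal. This delivers hydride to C2 in an Evans–Tishchenko reaction and gives (1R,5R)-5-hydroxy-2,2,4-trimethylcyclohex-3-en-1-yl 3-methylbutanoate A8.
- **Merits:** The isovalerate arrives without acylating agent or protecting group. The C2 alcohol allows C7 to be introduced by allylic transposition, which fixes the alkene at C1=C2 without ambiguity. In that respect it is better than the proton loss of step 4.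
- **Weak points:**
  - The key step only relays chirality, so an enantioselective access to A6 has to be added.
  - A6 is a β-hydroxy ketone that readily loses water to a cross-conjugated dienone.
  - The reaction class is established on acyclic β-hydroxy ketones. In a ring, the hydride transfer needs an axial C4–O and a bridged transition state while trivalent samarium holds both oxygens.
  - The C2 hydroxyl of A8 is trans to C4–O, so a suprafacial [2,3]-shift from it would place C7 on the wrong face. The relay must be read out in an anti-SN2′ sense at neopentyl C6 with a hydroxymethyl-anion equivalent, or inverted first. The ester excludes organolithium reagents.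
- **Comparison:** The chosen plan creates the absolute configuration catalytically in its first step and delivers C7 from the C4 oxygen, whose face is the correct one.

Key step: step 1

Assumption: (R)-SEGPHOS is taken to give the (4R)-carbinol, by analogy with the sense of induction of related iridium-catalysed tert-prenylations of aliphatic alcohols. Should the opposite sense be found, (S)-SEGPHOS is used and nothing else changes.

## Steps

Step 1
Reactants: 1 4-methylpent-4-en-1-ol; 2 3-methylbuta-1,2-diene
Product: 4 (4R)-3,3,7-trimethylocta-1,7-dien-4-ol, via 4-methylpent-4-enal 3 (not isolated)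
Conditions: [Ir(cod)Cl]2 (2.5 mol %), (R)-SEGPHOS (5 mol %), 3-nitrobenzoic acid (10 mol %), allyl acetate (10 mol %), Cs2CO3 (20 mol %), THF, 80 °C (catalyst pre-formation); then 1, 2 (4 equiv), toluene, 60 °C, sealed tube
Reagents that add atoms: none
Why: The pre-formed cyclometallated complex Ir(η3-C3H5)((R)-SEGPHOS)(κ2-C,O-3-NO2C6H3CO2) enters the cycle as a trivalent iridium alkoxide of 1; β-hydride elimination releases aldehyde 3 and an iridium hydride, which adds to the central carbon of allene 2 to give a 1,1-dimethylallyl iridium species. Its primary σ-allyl form binds 3 and transfers the allyl group through the tertiary terminus in a closed six-membered chair, and exchange of the resulting alkoxide with fresh 1 closes a redox-neutral cycle without any preformed organometallic. The closest known reaction type is the iridium-catalysed enantioselective tert-prenylation of primary alcohols, unactivated aliphatic ones included, with 1,1-dimethylallene under transfer hydrogenation. No ring is closed; the C4–C5 bond, the quaternary carbon C5 and the stereocentre C4 are formed. C4 is controlled by the catalyst alone: the bisphosphine and the C,O-benzoate leave one quadrant open, so that the aldehyde is bound with its chain equatorial in the chair and offers one face. Branched regioselectivity follows from the SE2′ geometry of the chair, because iridium rests on the unhindered CH2 terminus. The step also needs chemoselectivity toward the 1,1-disubstituted alkene of 1, which is a far poorer hydrometallation partner than the cumulated diene used in excess and is remote from the carbinol carbon, so it should remain a spectator.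

Step 2
Reactants: 4 (4R)-3,3,7-trimethylocta-1,7-dien-4-ol
Product: 5 (1R)-2,2,4-trimethylcyclohex-3-en-1-ol
Conditions: second-generation Grubbs catalyst (H2IMes)(PCy3)Cl2Ru=CHPh (5 mol %), CH2Cl2 (0.01 M), reflux, argon purge
Reagents that add atoms: none
Why: Ring-closing metathesis: the catalyst loads on the monosubstituted vinyl group and closes on the isopropenyl terminus to a six-membered trisubstituted alkene (C6=C1), aided by the Thorpe–Ingold effect of C5 and driven by loss of ethene. The C4 stereocentre is not involved.

Step 3
Reactants: 5 (1R)-2,2,4-trimethylcyclohex-3-en-1-ol
Product: 6 (4R)-4-[(2-methoxyethoxy)methoxy]-1,3,3-trimethylcyclohex-1-ene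
Conditions: MEMCl, iPr2NEt, CH2Cl2, 0 °C to reflux
Reagents that add atoms: 2-methoxyethoxymethyl chloride (MEMCl), COCCOCCl
Why: Standard MEM etherification of a hindered secondary alcohol with an α-chloro ether and an amine base; it brings in C7 at the formaldehyde oxidation level. The MEM group is chosen because its two distal oxygens chelate SnCl4 in step 4 and direct ionisation away from the ring oxygen.

Step 4
Reactants: 6 (4R)-4-[(2-methoxyethoxy)methoxy]-1,3,3-trimethylcyclohex-1-ene
Product: 8 (1S,5R)-2,8,8-trimethyl-6-oxabicyclo[3.2.1]oct-2-ene, via methylene oxocarbenium ion 7 (not isolated)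
Conditions: SnCl4 (1.5 equiv), CH2Cl2, −78 to −20 °C; aq. NaHCO3
Reagents that add atoms: none
Why: Acetal-initiated Prins cyclisation of the (3,5)-oxonium-ene type, known for homoallylic alcohols and ethers with a trisubstituted alkene: chelation-assisted loss of 2-methoxyethoxide gives 7, and C6 attacks its CH2 carbon in the Markovnikov sense (tertiary cation at C1; five-membered ring, exo with respect to the alkene, with the O=CH2 unit inside the new ring). The O–C7 bridge can span C4 and C6 on one face only, so C4 sets C6 as cis (6S). Proton loss toward the bridgehead is forbidden and should favour C2, giving the more substituted C1=C2 alkene, while any tertiary chloride re-ionises under SnCl4.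

Step 5
Reactants: 8 (1S,5R)-2,8,8-trimethyl-6-oxabicyclo[3.2.1]oct-2-ene; 9 3-methylbutanoyl chloride (isovaleryl chloride)
Product: 11 (1R,5S)-5-(iodomethyl)-4,6,6-trimethylcyclohex-3-en-1-yl 3-methylbutanoate, via isovaleryl iodide 10 (not isolated)
Conditions: 9, NaI, MeCN, 0 °C to rt, dark; aq. Na2S2O3
Reagents that add atoms: sodium iodide, [Na+].[I-]
Why: Acyl iodide cleavage of a cyclic ether: 10, formed by halide exchange, acylates the ether oxygen, and iodide opens the acyloxonium ion by SN2 at primary C7 rather than at the secondary, neopentyl C4. The C4–O bond is never broken, so C4 is retained, C6 is untouched, and ester and leaving group are installed in one operation.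

Step 6
Reactants: 11 (1R,5S)-5-(iodomethyl)-4,6,6-trimethylcyclohex-3-en-1-yl 3-methylbutanoate; 12 umbelliferone (7-hydroxycoumarin)
Product: 13 (1R,5S)-4,6,6-trimethyl-5-{[(2-oxo-2H-chromen-7-yl)oxy]methyl}cyclohex-3-en-1-yl 3-methylbutanoate
Conditions: Cs2CO3, DMF, 50 °C
Reagents that add atoms: none
Why: Williamson ether synthesis with a weakly basic caesium phenoxide and a primary iodide in a dipolar aprotic solvent, the usual way of attaching terpenyl residues to umbelliferone. Anhydrous carbonate should leave the lactone and the hindered ester intact, and no stereocentre takes part.

## Compound list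

1 | 4-methylpent-4-en-1-ol | CC(=C)CCCO | starting material
2 | 3-methylbuta-1,2-diene | CC(C)=C=C | starting material
3 | 4-methylpent-4-enal | CC(=C)CCC=O | intermediate
4 | (4R)-3,3,7-trimethylocta-1,7-dien-4-ol | C=C(C)CC[C@@H](O)C(C)(C)C=C | intermediate
5 | (1R)-2,2,4-trimethylcyclohex-3-en-1-ol | CC1=CC(C)(C)[C@H](O)CC1 | intermediate
6 | (4R)-4-[(2-methoxyethoxy)methoxy]-1,3,3-trimethylcyclohex-1-ene | CC1=CC(C)(C)[C@H](OCOCCOC)CC1 | intermediate
7 | methylidene[(1R)-2,2,4-trimethylcyclohex-3-en-1-yl]oxonium (oxocarbenium ion) | CC1=CC(C)(C)[C@H]([O+]=C)CC1 | intermediate
8 | (1S,5R)-2,8,8-trimethyl-6-oxabicyclo[3.2.1]oct-2-ene | CC1=CC[C@H]2OC[C@@H]1C2(C)C | intermediate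
9 | 3-methylbutanoyl chloride (isovaleryl chloride) | CC(C)CC(Cl)=O | starting material
10 | 3-methylbutanoyl iodide (isovaleryl iodide) | CC(C)CC(I)=O | intermediate
11 | (1R,5S)-5-(iodomethyl)-4,6,6-trimethylcyclohex-3-en-1-yl 3-methylbutanoate | CC1=CC[C@@H](OC(=O)CC(C)C)C(C)(C)[C@H]1CI | intermediate
12 | umbelliferone (7-hydroxycoumarin) | O=c1ccc2ccc(O)cc2o1 | starting material
13 | (1R,5S)-4,6,6-trimethyl-5-{[(2-oxo-2H-chromen-7-yl)oxy]methyl}cyclohex-3-en-1-yl 3-methylbutanoate | CC1=CC[C@@H](OC(=O)CC(C)C)C(C)(C)[C@H]1COc1ccc2ccc(=O)oc2c1 | target

## Step count and least certain steps

Total steps: 6. Longest linear sequence: 6 (from 1 and 2 to 13).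

**Step 1 (key step).**
- **Risk:** Conversion may stall or enantioselectivity may erode, because 1 is an unbranched aliphatic alcohol that dehydrogenates less readily than a benzylic one. The transient aldehyde is enolisable and, as a γ,δ-unsaturated aldehyde, open to metal-induced side reactions. The iridium hydride may move the 1,1-disubstituted double bond, and the low-boiling allene may escape or oligomerise.
- **Fallback:** It sets out from 1 and 2 and returns at 4. It replaces catalysis by a stoichiometric chiral allylborane while forming the same C4–C5 bond. Alcohol 1 is oxidised (TEMPO, PhI(OAc)2) to 3, which is now isolated. Allene 2 is hydroborated at its terminal double bond with (−)-diisopinocampheylborane (from (+)-α-pinene) to give B-(3-methylbut-2-enyl)diisopinocampheylborane F1. This adds to 3 at −78 °C through its tertiary carbon in a chair transition state, and NaOH/H2O2 work-up gives 4.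

**Step 4.**
- **Risk:** Closure onto neopentyl C6 with the O=CH2 unit inside the forming five-membered ring may be slow. The oxocarbenium ion could then escape by 2-oxonia-Cope cleavage of the C4–C5 bond, which the gem-dimethyl group favours, or by simple loss of the acetal. Proton loss toward the methyl group or chloride capture would erode the alkene regiochemistry. The HCl released may protonate the alkene of unreacted 6 and trigger transannular etherification between the C4 oxygen and C1.
- **Fallback:** It sets out from 5 and returns at 11. It delivers C7 by a hydroxyl-directed cyclopropanation and fixes the alkene by a cyclopropylcarbinyl–homoallyl rearrangement.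
  - Acylation of 5 with 9 (pyridine, DMAP) gives (1R)-2,2,4-trimethylcyclohex-3-en-1-yl 3-methylbutanoate F2.
  - Allylic oxidation of the ring CH2 at C2 (CrO3, 3,5-dimethylpyrazole, CH2Cl2) gives (1R)-2,2,4-trimethyl-5-oxocyclohex-3-en-1-yl 3-methylbutanoate F3.
  - Luche reduction (NaBH4, CeCl3·7H2O, MeOH), by axial hydride delivery to the conformer with an equatorial ester, gives the cis alcohol (1R,5S)-5-hydroxy-2,2,4-trimethylcyclohex-3-en-1-yl 3-methylbutanoate F4.
  - Simmons–Smith cyclopropanation (Et2Zn, CH2I2), directed by the C2 hydroxyl to the face that also carries C4–O, gives (1R,3R,5S,6R)-5-hydroxy-2,2,6-trimethylbicyclo[4.1.0]heptan-3-yl 3-methylbutanoate F5.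
  - MgI2 in refluxing Et2O ionises the carbinol. Iodide attacks the cyclopropane CH2, the C1–C7 bond breaks, and the C1=C2 alkene forms, which gives 11.

**Step 6.**
- **Risk:** Substitution at the β-branched C7 may be slower than E2 loss of the allylic C6–H, which leads to a conjugated diene. Acyl transfer from C4 to the phenoxide would free an alkoxide that recloses the oxabicycle.
- **Fallback:** It sets out from 11 and returns at 13. It replaces the base-mediated alkylation by a redox condensation under neutral conditions.
  - The less basic formate ion (HCO2Na, DMF, 70 °C) converts 11 into (1R,5S)-5-[(formyloxy)methyl]-4,6,6-trimethylcyclohex-3-en-1-yl 3-methylbutanoate F6.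
  - Mild methanolysis (KHCO3, MeOH, 0 °C) removes only the formyl group and gives (1R,5S)-5-(hydroxymethyl)-4,6,6-trimethylcyclohex-3-en-1-yl 3-methylbutanoate F7.
  - Mitsunobu reaction of F7 with 12 (PPh3, DIAD, THF) gives 13.

**Step 5.**
- **Risk:** Acylation of an ether oxygen next to the neopentyl C4 may be sluggish. Traces of HI may add to or shift the trisubstituted alkene. Partial ionisation at C4 would scramble that centre or start a methyl shift from C5.
- **Fallback:** It sets out from 8 and returns at 11. It separates ether cleavage from acylation.
  - Me2BBr (CH2Cl2, 0 °C; aqueous work-up) opens the ether by bromide attack at C7 to (1R,5S)-5-(bromomethyl)-4,6,6-trimethylcyclohex-3-en-1-ol F8.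
  - Acylation with 9 (pyridine, DMAP), without strong base so that the ether cannot reclose, gives (1R,5S)-5-(bromomethyl)-4,6,6-trimethylcyclohex-3-en-1-yl 3-methylbutanoate F9.
  - Finkelstein exchange (NaI, acetone, reflux) gives 11.

**Step 2.**
- **Risk:** Both alkenes are slow metathesis partners, one being on a quaternary carbon and the other 1,1-disubstituted. Catalyst decay may therefore outpace ring closure. Ruthenium hydrides formed on decay may move the isopropenyl double bond inward and end the reaction. The volatile product may be lost on concentration.
- **Fallback:** It sets out from 4 and returns at 5. It forms the same C1=C6 bond by reductive carbonyl coupling.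
  - Silylation (TBSOTf, 2,6-lutidine) gives (4R)-4-[(tert-butyldimethylsilyl)oxy]-3,3,7-trimethylocta-1,7-diene F10.
  - Ozonolysis of both alkenes (O3, CH2Cl2, −78 °C; Me2S) gives (3R)-3-[(tert-butyldimethylsilyl)oxy]-2,2-dimethyl-6-oxoheptanal F11.
  - Intramolecular McMurry coupling (TiCl3(DME)1.5, zinc–copper couple, DME, reflux, slow addition) gives tert-butyldimethyl{[(1R)-2,2,4-trimethylcyclohex-3-en-1-yl]oxy}silane F12.
  - Bu4NF (THF) gives 5.

## Further compounds

F1 | step 1 | B-(3-methylbut-2-enyl)diisopinocampheylborane (from (+)-α-pinene) | CC(C)=CCB([C@@H]1C[C@@H]2C[C@@H](C2(C)C)[C@H]1C)[C@@H]1C[C@@H]2C[C@@H](C2(C)C)[C@H]1C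
F2 | step 4 | (1R)-2,2,4-trimethylcyclohex-3-en-1-yl 3-methylbutanoate | CC1=CC(C)(C)[C@H](OC(=O)CC(C)C)CC1
F3 | step 4 | (1R)-2,2,4-trimethyl-5-oxocyclohex-3-en-1-yl 3-methylbutanoate | CC1=CC(C)(C)[C@H](OC(=O)CC(C)C)CC1=O
F4 | step 4 | (1R,5S)-5-hydroxy-2,2,4-trimethylcyclohex-3-en-1-yl 3-methylbutanoate | CC1=CC(C)(C)[C@H](OC(=O)CC(C)C)C[C@@H]1O
F5 | step 4 | (1R,3R,5S,6R)-5-hydroxy-2,2,6-trimethylbicyclo[4.1.0]heptan-3-yl 3-methylbutanoate | C[C@@]12C[C@@H]1C(C)(C)[C@H](OC(=O)CC(C)C)C[C@@H]2O
F6 | step 6 | (1R,5S)-5-[(formyloxy)methyl]-4,6,6-trimethylcyclohex-3-en-1-yl 3-methylbutanoate | CC1=CC[C@@H](OC(=O)CC(C)C)C(C)(C)[C@H]1COC=O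
F7 | step 6 | (1R,5S)-5-(hydroxymethyl)-4,6,6-trimethylcyclohex-3-en-1-yl 3-methylbutanoate | CC1=CC[C@@H](OC(=O)CC(C)C)C(C)(C)[C@H]1CO
F8 | step 5 | (1R,5S)-5-(bromomethyl)-4,6,6-trimethylcyclohex-3-en-1-ol | CC1=CC[C@@H](O)C(C)(C)[C@H]1CBr
F9 | step 5 | (1R,5S)-5-(bromomethyl)-4,6,6-trimethylcyclohex-3-en-1-yl 3-methylbutanoate | CC1=CC[C@@H](OC(=O)CC(C)C)C(C)(C)[C@H]1CBr
F10 | step 2 | (4R)-4-[(tert-butyldimethylsilyl)oxy]-3,3,7-trimethylocta-1,7-diene | C=C(C)CC[C@@H](O[Si](C)(C)C(C)(C)C)C(C)(C)C=C
F11 | step 2 | (3R)-3-[(tert-butyldimethylsilyl)oxy]-2,2-dimethyl-6-oxoheptanal | CC(=O)CC[C@@H](O[Si](C)(C)C(C)(C)C)C(C)(C)C=O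
F12 | step 2 | tert-butyldimethyl{[(1R)-2,2,4-trimethylcyclohex-3-en-1-yl]oxy}silane | CC1=CC(C)(C)[C@H](O[Si](C)(C)C(C)(C)C)CC1
A1 | alternative 1 | (1S,5R)-2,7,7-trimethylbicyclo[3.1.1]hept-2-en-6-one (chrysanthenone) | CC1=CC[C@H]2C(=O)[C@@H]1C2(C)C
A2 | alternative 1 | (1S,5R)-2,8,8-trimethyl-6-oxabicyclo[3.2.1]oct-2-en-7-one | CC1=CC[C@H]2OC(=O)[C@@H]1C2(C)C
A3 | alternative 1 | (1R,5S)-5-(hydroxymethyl)-4,6,6-trimethylcyclohex-3-en-1-ol | CC1=CC[C@@H](O)C(C)(C)[C@H]1CO
A4 | alternative 2 | 3-methoxy-2,6-dimethylbenzoic acid | COc1ccc(C)c(C(=O)O)c1C
A5 | alternative 2 | racemic 3-methoxy-2,6-dimethylcyclohexa-2,5-diene-1-carboxylic acid | COC1=C(C)C(C(=O)O)C(C)=CC1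
A6 | alternative 3 | (5R)-5-hydroxy-2,4,4-trimethylcyclohex-2-en-1-one | CC1=CC(C)(C)[C@H](O)CC1=O
A7 | alternative 3 | 3-methylbutanal (isovaleraldehyde) | CC(C)CC=O
A8 | alternative 3 | (1R,5R)-5-hydroxy-2,2,4-trimethylcyclohex-3-en-1-yl 3-methylbutanoate | CC1=CC(C)(C)[C@H](OC(=O)CC(C)C)C[C@H]1O
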